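**Strategy.** Everything rests on cutting the carbocycle of the 6H-isochromen-6-one core (isochromene numbering) at C4a=C5 and C7–C8. The cut exploits that C5 and C7 both flank the C6 ketone, while C4a and C8 stand 1,3 across C8a, like the ring carbonyl and the formyl carbon of a 3-formyl-4-pyranone. In one flask a chiral boron enolate, made by 1,4-hydroboration of a 2-silyloxy enone, adds through C7 to the aldehyde and sets both stereocentres; TiCl4/Bu3N then closes the C5 methyl group onto the pyranone carbonyl, and ring oxygen O2 expels the carbinol oxygen. The precursors are a formylpyranone from kojic acid and an enol silane from biacetyl.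

Key step: step 6

Assumption: the facial sense of the enolborinate made from (+)-α-pinene is taken from the chair model that holds for the related (Z)-enolborinates and allylboranes (si-face attack on RCHO).

Step 1
Reactants: 1 kojic acid
Product: 2 6-(hydroxymethyl)-4-oxo-4H-pyran-3-yl trifluoromethanesulfonate
Conditions: PhNTf2, Et3N, DMF, 0 °C to rt
Reagents that add atoms: N-phenylbis(trifluoromethanesulfonimide), O=S(=O)(N(c1ccccc1)S(=O)(=O)C(F)(F)F)C(F)(F)F
Why: Chemoselective O-sulfonylation: Et3N deprotonates only the acidic enolic 5-OH (a vinylogous acid), whose oxyanion takes the triflyl group from the mild donor PhNTf2, while the neutral primary alcohol stays free.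

Step 2
Reactants: 2 6-(hydroxymethyl)-4-oxo-4H-pyran-3-yl trifluoromethanesulfonate
Product: 4 tert-butyl (E)-3-[4-oxo-5-(trifluoromethylsulfonyloxy)-4H-pyran-2-yl]prop-2-enoate, via pyranone aldehyde 3 (not isolated)
Conditions: MnO2, Ph3P=CHCO2t-Bu, CH2Cl2, rt
Reagents that add atoms: (tert-butoxycarbonylmethylene)triphenylphosphorane, CC(C)(C)OC(=O)C=P(c1ccccc1)(c1ccccc1)c1ccccc1
Why: Tandem MnO2 oxidation/Wittig olefination: the allylic-type alcohol is oxidised and the hydrate-prone aldehyde 3 is trapped at once by the stabilised ylide, which gives the (E)-enoate.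

Step 3
Reactants: 4 tert-butyl (E)-3-[4-oxo-5-(trifluoromethylsulfonyloxy)-4H-pyran-2-yl]prop-2-enoate
Product: 5 tert-butyl (E)-3-(5-formyl-4-oxo-4H-pyran-2-yl)prop-2-enoate
Conditions: Pd(OAc)2, dppp, CO (1 atm), Et3SiH, Et3N, DMF, 60 °C
Reagents that add atoms: carbon monoxide, [C-]#[O+]
Why: Palladium-catalysed reductive carbonylation of an enol triflate: zerovalent palladium inserts into the electron-poor C–OTf bond, CO inserts, and the silane delivers hydride to the acylpalladium species faster than it touches the enoate.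

Step 4
Reactants: 6 butane-2,3-dione (biacetyl)
Product: 7 3-(triethylsilyloxy)but-3-en-2-one
Conditions: TESOTf (1 equiv), Et3N, CH2Cl2, 0 °C
Reagents that add atoms: triethylsilyl trifluoromethanesulfonate, CC[Si](CC)(CC)OS(=O)(=O)C(F)(F)F
Why: Soft enolisation and O-silylation of one carbonyl group of the 1,2-diketone with one equivalent of silyl triflate gives the 2-silyloxy enone, the second carbonyl being deactivated by conjugation.

Step 5
Reactants: 8 (+)-α-pinene (two equivalents)
Product: 9 (−)-diisopinocampheylborane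
Conditions: BH3·SMe2, THF, 0 °C, crystallisation
Reagents that add atoms: borane–dimethyl sulfide, C[S+](C)[BH3-]
Why: Hydroboration of the trisubstituted alkene from the face opposite the gem-dimethyl bridge stops for steric reasons at the dialkylborane, which crystallises from the mixture and thereby gains optical purity.

Step 6
Reactants: 5 tert-butyl (E)-3-(5-formyl-4-oxo-4H-pyran-2-yl)prop-2-enoate; 7 3-(triethylsilyloxy)but-3-en-2-one; 9 (−)-diisopinocampheylborane
Product: 13 tert-butyl (E)-3-[(7R,8R)-8-hydroxy-7-methyl-6-oxo-7-(triethylsilyloxy)-7,8-dihydro-6H-isochromen-3-yl]prop-2-enoate, via enolborinate 10 (not isolated), via boron aldolate 11 (not isolated), via titanium-bound carbinol 12 (not isolated)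
Conditions: 7, 9, Et2O, 0 °C; then 5, CH2Cl2, −78 to −40 °C; then TiCl4, Bu3N, CH2Cl2, −78 to −20 °C; pH 7 buffer
Reagents that add atoms: none
Why: Proposed new method: borane 9 adds 1,4 to the s-cis form of enone 7 and so gives only enolborinate 10 with the new C7 methyl cis to O–B; 10 adds to the formyl carbon C8 of 5 through a Zimmerman–Traxler chair (bond C7–C8), then TiCl4 takes O8 over from boron, Bu3N enolises the only acidic site left (the C5 methyl), C5 adds to the pyranone carbonyl C4a, and carbinol 12, flanked by two enol ethers of O2, ionises to a pyrylium ion that loses H-5 (bond C4a=C5). Closest known reaction types: the diisopinocampheylborane reductive aldol of acrylamides and enones, the TiCl4/amine aldol between two ketones and the Stork–Danheiser sequence (1,2-addition to a vinylogous ester, then loss of the carbinol oxygen); new are a 2-silyloxy enone as donor and a 4-pyranone carbonyl as acceptor. One ring is closed, the carbocycle C4a–C5–C6–C7–C8–C8a, in the 6-(enolendo)-exo-trig mode. C8 is set by the isopinocampheyl groups, which should expose the si face of the aldehyde, and C7 by the enolate geometry in the chair (methyl syn, silyloxy anti to O8 in the open chain), which is the cis-7,8-dioxygen pattern of the ring, (7R,8R). Two selectivities are needed: attack at CHO and not at C1 in the first stage, secured because the neutral boron enolate reacts only with a carbonyl oxygen bound to boron, and closure at C4a and not at C1 (both would give six-membered rings), secured because one titanium centre can hold O8, the enolate O6 and O4a together (1,3,5 on the new ring) and so places C5 over C4a, whereas in a closure at C1 O6 and O4a lie at opposite ends. The loss of the C4a oxygen to titanium makes the closure irreversible.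

Step 7
Reactants: 14 methyl orsellinate
Product: 15 methyl 2,4-bis(methoxymethoxy)-6-methylbenzoate
Conditions: NaH, MOMCl, DMF, 0 °C to rt
Reagents that add atoms: chloromethyl methyl ether, COCCl
Why: Williamson-type O-alkylation of both phenoxides; NaH is needed because the 2-OH is hydrogen-bonded to the ester.

Step 8
Reactants: 15 methyl 2,4-bis(methoxymethoxy)-6-methylbenzoate
Product: 16 2,4-bis(methoxymethoxy)-6-methylbenzoic acid
Conditions: KOH, MeOH/H2O, reflux; then 1 M HCl to pH 4, 0 °C
Reagents that add atoms: potassium hydroxide, [K+].[OH-]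
Why: Saponification of the doubly ortho-substituted ester needs forcing basic conditions, which the MOM acetals tolerate, and mild acidification keeps them intact.

Step 9
Reactants: 13 tert-butyl (E)-3-[(7R,8R)-8-hydroxy-7-methyl-6-oxo-7-(triethylsilyloxy)-7,8-dihydro-6H-isochromen-3-yl]prop-2-enoate; 16 2,4-bis(methoxymethoxy)-6-methylbenzoic acid
Product: 18 (7R,8R)-3-[(E)-3-tert-butoxy-3-oxoprop-1-enyl]-7-methyl-6-oxo-7-(triethylsilyloxy)-7,8-dihydro-6H-isochromen-8-yl 2,4-bis(methoxymethoxy)-6-methylbenzoate, via acid chloride 17 (not isolated)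
Conditions: 16, 1-chloro-N,N,2-trimethylprop-1-en-1-amine, CH2Cl2, 0 °C; then 13, DMAP, Et3N, CH2Cl2, 0 °C to 40 °C
Reagents that add atoms: none
Why: Acylation of the only free hydroxyl group (C8–OH) by the acid chloride, made under neutral conditions so that the MOM acetals survive, under nucleophilic catalysis by DMAP; the C8–O bond is not touched, so the configuration is kept.

Step 10
Reactants: 18 fully protected derivative of the target
Product: 19 target
Conditions: TFA/CH2Cl2/H2O (10:10:1), 0 °C to rt
Reagents that add atoms: none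
Why: Acidolysis removes all four acid-labile groups (tert-butyl ester by E1 loss of isobutene, MOM acetals and silyl ether by hydrolysis), while protonation at O6 to a hydroxypyrylium ion should guard the allylic C8 ester against ionisation, so that C7 and C8 are untouched.

**Compound list**

1 | kojic acid, 5-hydroxy-2-(hydroxymethyl)-4H-pyran-4-one | OCC1=CC(=O)C(O)=CO1 | starting material
2 | 6-(hydroxymethyl)-4-oxo-4H-pyran-3-yl trifluoromethanesulfonate | OCC1=CC(=O)C(OS(=O)(=O)C(F)(F)F)=CO1 | intermediate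
3 | 6-formyl-4-oxo-4H-pyran-3-yl trifluoromethanesulfonate | O=CC1=CC(=O)C(OS(=O)(=O)C(F)(F)F)=CO1 | intermediate
4 | tert-butyl (E)-3-[4-oxo-5-(trifluoromethylsulfonyloxy)-4H-pyran-2-yl]prop-2-enoate | CC(C)(C)OC(=O)/C=C/C1=CC(=O)C(OS(=O)(=O)C(F)(F)F)=CO1 | intermediate
5 | tert-butyl (E)-3-(5-formyl-4-oxo-4H-pyran-2-yl)prop-2-enoate | CC(C)(C)OC(=O)/C=C/C1=CC(=O)C(C=O)=CO1 | intermediate
6 | butane-2,3-dione (biacetyl) | CC(=O)C(C)=O | starting material
7 | 3-(triethylsilyloxy)but-3-en-2-one | C=C(O[Si](CC)(CC)CC)C(C)=O | intermediate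
8 | (+)-α-pinene, (1R,5R) | CC1=CC[C@@H]2C[C@H]1C2(C)C | starting material
9 | (−)-diisopinocampheylborane, from (+)-α-pinene | [H]B([C@@H]1C[C@@H]2C[C@H]([C@H]1C)C2(C)C)[C@@H]1C[C@@H]2C[C@H]([C@H]1C)C2(C)C | intermediate
10 | (E)-2-(diisopinocampheylboryloxy)-3-(triethylsilyloxy)but-2-ene, C7 methyl cis to O–B | C/C(O[Si](CC)(CC)CC)=C(/C)OB([C@@H]1C[C@@H]2C[C@H]([C@H]1C)C2(C)C)[C@@H]1C[C@@H]2C[C@H]([C@H]1C)C2(C)C | intermediate
11 | tert-butyl (E)-3-{5-[(1R,2R)-1-(diisopinocampheylboryloxy)-2-methyl-3-oxo-2-(triethylsilyloxy)butyl]-4-oxo-4H-pyran-2-yl}prop-2-enoate | B([C@@H]1C[C@@H]2C[C@H]([C@H]1C)C2(C)C)([C@@H]1C[C@@H]2C[C@H]([C@H]1C)C2(C)C)O[C@@H]([C@@](C)(O[Si](CC)(CC)CC)C(C)=O)C1=COC(/C=C/C(=O)OC(C)(C)C)=CC1=O | intermediate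
12 | tert-butyl (E)-3-[(4aS,7R,8R)-4a,8-dihydroxy-7-methyl-6-oxo-7-(triethylsilyloxy)-4a,5,7,8-tetrahydro-6H-isochromen-3-yl]prop-2-enoate, in the flask as its titanium alkoxide, drawn protonated | O[C@@H]1C2=COC(/C=C/C(=O)OC(C)(C)C)=C[C@@]2(O)CC(=O)[C@]1(C)O[Si](CC)(CC)CC | intermediate
13 | tert-butyl (E)-3-[(7R,8R)-8-hydroxy-7-methyl-6-oxo-7-(triethylsilyloxy)-7,8-dihydro-6H-isochromen-3-yl]prop-2-enoate | O[C@@H]1C2=COC(/C=C/C(=O)OC(C)(C)C)=CC2=CC(=O)[C@]1(C)O[Si](CC)(CC)CC | intermediate
14 | methyl orsellinate, methyl 2,4-dihydroxy-6-methylbenzoate | COC(=O)c1c(C)cc(O)cc1O | starting material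
15 | methyl 2,4-bis(methoxymethoxy)-6-methylbenzoate | COCOc1cc(C)c(C(=O)OC)c(OCOC)c1 | intermediate
16 | 2,4-bis(methoxymethoxy)-6-methylbenzoic acid | COCOc1cc(C)c(C(=O)O)c(OCOC)c1 | intermediate
17 | 2,4-bis(methoxymethoxy)-6-methylbenzoyl chloride | COCOc1cc(C)c(C(=O)Cl)c(OCOC)c1 | intermediate
18 | (7R,8R)-3-[(E)-3-tert-butoxy-3-oxoprop-1-enyl]-7-methyl-6-oxo-7-(triethylsilyloxy)-7,8-dihydro-6H-isochromen-8-yl 2,4-bis(methoxymethoxy)-6-methylbenzoate | COCOc1cc(C)c(C(=O)O[C@@H]2C3=COC(/C=C/C(=O)OC(C)(C)C)=CC3=CC(=O)[C@]2(C)O[Si](CC)(CC)CC)c(OCOC)c1 | intermediate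
19 | target, (7R,8R), 7-OH and 8-acyloxy cis | Cc1cc(O)cc(O)c1C(=O)O[C@@H]1C2=COC(/C=C/C(=O)O)=CC2=CC(=O)[C@]1(C)O | target

**Total steps:** 10. **Longest linear sequence:** 6 (steps 1, 2, 3, 6, 9, 10).

**Steps most likely to fail**

Step 6. The C5 enolate may close at C1 (conjugate attack followed by opening of the pyranone) instead of at C4a, or the sequence may stall after the first bond. The fallback uses known reaction types only, sets out from 11 and comes back at 18.
- The flask is worked up after the boron aldol stage (MeOH, pH 7 buffer) to give the open aldol F1.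
- O8 is acylated with 17 (DMAP, Et3N) to the open-chain orsellinate F2, which also blocks retro-aldol cleavage.
- TMSOTf/Et3N gives the trimethylsilyl enol ether F3, and NBS gives the bromoketone F4.
- Lawesson's reagent (toluene, 60 °C) converts the electron-rich pyranone carbonyl into the pyranthione F5. Its sulfur is alkylated by C5–Br to give the bridged 4-(alkylthio)pyrylium bromide F6.
- PPh3/Et3N then brings about an Eschenmoser sulfide contraction (episulfide across C4a–C5, sulfur taken up by the phosphine). The sulfur tether allows carbon–carbon bond formation only at C4a, and the product is 18.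

Step 3. The amine base may attack the very electrophilic formylpyranone as it forms, or the silane may reduce the C–OTf bond before CO inserts. The fallback sets out from 4 and comes back at 5.
- Suzuki–Miyaura vinylation with potassium vinyltrifluoroborate (PdCl2(dppf), Et3N, n-PrOH, 80 °C) gives the vinylpyranone F7.
- Lemieux–Johnson cleavage (OsO4 cat., NaIO4, 2,6-lutidine, dioxane/H2O) of the terminal, more electron-rich alkene leaves the enoate alone and gives 5.

Step 9. Acylation may be too slow because both partners are hindered, so that the acid chloride is lost to side reactions. The fallback changes the order of events, sets out from 13 and comes back at 19.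
- HF·pyridine (THF, 0 °C) first removes the silyl group to give the cis-diol F8.
- The now less shielded secondary C8–OH of F8 is acylated by 17, in preference to the tertiary C7–OH, to give the mono-ester F9.
- The TFA conditions of step 10 convert F9 into 19.

**Further compounds**
F1 | step 6 | tert-butyl (E)-3-{5-[(1R,2R)-1-hydroxy-2-methyl-3-oxo-2-(triethylsilyloxy)butyl]-4-oxo-4H-pyran-2-yl}prop-2-enoate | O[C@@H]([C@@](C)(O[Si](CC)(CC)CC)C(C)=O)C1=COC(/C=C/C(=O)OC(C)(C)C)=CC1=O
F2 | step 6 | O8-[2,4-bis(methoxymethoxy)-6-methylbenzoate] of F1 | COCOc1cc(C)c(C(=O)O[C@@H]([C@@](C)(O[Si](CC)(CC)CC)C(C)=O)C2=COC(/C=C/C(=O)OC(C)(C)C)=CC2=O)c(OCOC)c1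
F3 | step 6 | trimethylsilyl enol ether of F2 (C5=C6) | COCOc1cc(C)c(C(=O)O[C@@H]([C@@](C)(O[Si](CC)(CC)CC)C(=C)O[Si](C)(C)C)C2=COC(/C=C/C(=O)OC(C)(C)C)=CC2=O)c(OCOC)c1
F4 | step 6 | C5-bromoketone of F2 | COCOc1cc(C)c(C(=O)O[C@@H]([C@@](C)(O[Si](CC)(CC)CC)C(=O)CBr)C2=COC(/C=C/C(=O)OC(C)(C)C)=CC2=O)c(OCOC)c1
F5 | step 6 | 4H-pyran-4-thione of F4 | COCOc1cc(C)c(C(=O)O[C@@H]([C@@](C)(O[Si](CC)(CC)CC)C(=O)CBr)C2=COC(/C=C/C(=O)OC(C)(C)C)=CC2=S)c(OCOC)c1
F6 | step 6 | bridged 4-(alkylthio)pyrylium bromide (seven-membered ring C4a–S–C5–C6–C7–C8–C8a) | [Br-].COCOc1cc(C)c(C(=O)O[C@@H]2c3c[o+]c(/C=C/C(=O)OC(C)(C)C)cc3SCC(=O)[C@]2(C)O[Si](CC)(CC)CC)c(OCOC)c1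
F7 | step 3 | tert-butyl (E)-3-(4-oxo-5-vinyl-4H-pyran-2-yl)prop-2-enoate | C=CC1=COC(/C=C/C(=O)OC(C)(C)C)=CC1=O
F8 | step 9 | tert-butyl (E)-3-[(7R,8R)-7,8-dihydroxy-7-methyl-6-oxo-7,8-dihydro-6H-isochromen-3-yl]prop-2-enoate | O[C@@H]1C2=COC(/C=C/C(=O)OC(C)(C)C)=CC2=CC(=O)[C@]1(C)O
F9 | step 9 | (7R,8R)-3-[(E)-3-tert-butoxy-3-oxoprop-1-enyl]-7-hydroxy-7-methyl-6-oxo-7,8-dihydro-6H-isochromen-8-yl 2,4-bis(methoxymethoxy)-6-methylbenzoate | COCOc1cc(C)c(C(=O)O[C@@H]2C3=COC(/C=C/C(=O)OC(C)(C)C)=CC3=CC(=O)[C@]2(C)O)c(OCOC)c1
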